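Readings and results are simulated for substances that don't exist, and the scatter is random.

**The start.** No constant of this flask was given to me, so I began from the rates that the two earlier runs showed.

| flask | solid substrate | gas phase | remark | time |
|---|---|---|---|---|
| eta | 21 mM | 1.5 mM (held) | run made earlier |  |
| delta | 140 mM | 1.5 mM (held) | run made earlier |  |
| larch | 100 mM | 1.5 mM (held) |  | 8.0 min |
| cedar | 33 mM | 1.5 mM (held) |  | 8.0 min |
| maple | 50 mM | 1.5 mM (held) |  | 8.0 min |
| elm | 15 mM | 1.5 mM (held) |  | 8.0 min |

| run | time / min | target / % | solid substrate / % |
|---|---|---|---|
| eta | 1.33 | 3 | 89 |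
| eta | 2.50 | 6 | 79 |
| eta | 4.00 | 10 | 69 |
| eta | 5.00 | 14 | 62 |
| eta | 6.00 | 17 | 53 |
| eta | 8.00 | 23 | 40 |
| delta | 1.33 | 1 | 97 |
| delta | 2.50 | 0 | 95 |
| delta | 4.00 | 0 | 94 |
| delta | 5.00 | 1 | 95 |
| delta | 6.00 | 2 | 94 |
| delta | 8.00 | 3 | 90 |

(readings scatter by 1.5 percentage points)

- solid, in amounts per volume of the solution: solid substrate
- at the start none of the gas phase is in solution
- at the start none of the solid substrate is in solution
- what has only dissolved of solid substrate counts as not reacted

- the flasks put in order of amount of target, in percent of the solid substrate charged, best first, at 8.0 min (larch / cedar / maple / elm)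
- the amount of target, in percent of the solid substrate charged of the flask you put first, at 8.0 min
- the amount of target, in percent of the solid substrate charged of the flask you put last, at 8.0 min

**Two rates.** Eta lost 1.57 mM min⁻¹ of solid substrate and delta 1.75 mM min⁻¹, on a charge 6.67 times eta's. So I took the reaction as zero order in the charge. The integral of such a rate over a given time is the same amount in each flask. I call the concentration of target made by the reading time, as read from eta, the ration, 4.83 mM, and the percent yield is the ration over the charge. Delta gave 4.20 mM, but its percentages carry the same scatter on a larger charge, so I kept eta's value.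

**The ladder.** Charge over eta's loss gave the time the solid substrate should last: 9.52 min for elm, 21.0 min for cedar, 31.7 min for maple and 63.5 min for larch. The reading at 8.0 min comes before each of these, though narrowly for elm. I therefore reckoned 32.2% for elm, 14.6% for cedar, 9.66% for maple and 4.83% for larch.

**The forecast.** It gave elm > cedar > maple > larch, with 29% at the top and 4.5% at the bottom, and it spoke of “a zero-order, saturation- or dissolution-limited regime, independent of load”. Its order was mine. Its top lay lower than my figure for elm.

**The result.** The flasks gave elm > cedar > maple > larch, with 31.0% and 4.65%.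

    gas phase ⇌ dissolved gas, rate k1*(csat - [dissolved gas]) (kL = 4.40 min⁻¹)
    starting material + dissolved gas → target (k = 330 L mol⁻¹ min⁻¹)
    starting material → side product (k = 0.330 min⁻¹)
    dissolved gas + target → over-reaction product (k = 55.0 L mol⁻¹ min⁻¹)
    solid substrate ⇌ starting material, rate k5*(cs5 - [starting material]) while solid is left; crystals form when [starting material] > cs5 (solubility = 16.0 mM, k = 0.110 min⁻¹)

**The neighbour.** Elm's yield came to 4.65 mM of target and larch's to 4.65 mM, beside my ration of 4.83 mM. Elm still held 16.4% of its charge as solid substrate at 8.00 min. The neighbouring flask is larch with 40 mM of solid substrate. The ration over that charge gave 12.1%, and that flask held 11.6% of target at 8.00 min.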